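The reading comes at 1.0 h, and it is the excess of left-handed product over right-handed product.

    coupling partner + free catalyst + left-handed substrate → free catalyst + left-handed product (k1 = 300 /M²/min, Ea1 = 38.0 kJ/mol)
    coupling partner + free catalyst + right-handed substrate → free catalyst + right-handed product (k2 = 9.4 /M²/min, Ea2 = 42.0 kJ/mol)
    free catalyst → spent catalyst A (k3 = 0.011 /min, Ea3 = 99.0 kJ/mol)
    left-handed product ⇌ right-handed product (k4 = 0.012 /min, Ea4 = 95.0 kJ/mol)
    2 free catalyst → spent catalyst B (k5 = 5.5 /M/min, Ea5 = 54.0 kJ/mol)
    (constants at 50 °C)

all flasks: left-handed substrate 0.050 M; coupling partner 0.0300 M; free catalyst 1.2 mM; right-handed substrate 0.050 M; time 1.0 h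
- zeta: temperature 80 °C
- beta: temperature −10 °C
- gamma: temperature 50 °C
- alpha: temperature 20 °C

- free catalyst is single-handed; left-handed substrate and right-handed substrate are mirror images of each other, charged as a racemate, each of them at the stated concentration
- two of one species on the left: rate k times its square, two consumed each time
- constants are those at 50 °C; use the activation energies for any other temperature
- an excess is the difference of the two amounts in percent of their sum
- an excess is below zero if the other one leads

- the flask that comes out highest in excess of left-handed product over right-handed product, or "all alike" when all lie within 1.5 percentage points (zeta / beta / gamma / alpha / all alike)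
- excess of left-handed product over right-handed product at the end, zeta
- excess of left-handed product over right-handed product at the end, beta
- excess of left-handed product over right-handed product at the end, gamma
- excess of left-handed product over right-handed product at the end, alpha

The zero of my scale is the racemate: the two products have the same energy, so their interconversion ends at excess zero, and it wipes out any excess at twice its rate constant, both ways together. For gamma, at 50 °C, that gives 1.44: this is the racemisation number N, twice the interconversion constant at the flask's temperature times the reading time. It counts the e-foldings of excess that the oldest product has undergone. Fresh product carries the excess set by the selectivity factor, the ratio of the two coupling constants, with the substrates taken as equal. At 50 °C that factor is 31.9, so gamma's fresh product stands at 93.9%.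

Is N enough? Steady making would keep a fraction (​1 − e^(−N))/N, which gives 49.8% for gamma. But in gamma free catalyst starts falling at 0.0242 /min, about as fast as the excess decays at 0.0240 /min, so the making fades and the product is older than under steady making. With the two rates equal, each slice of product contributes the same surviving excess, and the kept fraction becomes F = N e^(−N)/(1 − e^(−N)). So gamma comes to 42.0%.

For beta, N is 4.54 × 10⁻⁴ and the selectivity factor 44.8, which gives 95.6%. For alpha, N is 0.0386 and the factor 37.2, which gives 92.9%. F was set up for equal rates, but beta and alpha stand at N far below 1, and there even the oldest product keeps nearly all of its excess. For zeta, N is 29.0, with a relaxation half-life of 1.43 min, far shorter than the hour. Free catalyst in zeta starts falling at 0.324 /min, which gives a time of 3.09 min, also far shorter than the hour, so the making in zeta fades early and I expect zero there. Beta comes out highest on my reckoning.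

The forecast gives 0% for zeta, 95.6% for beta, 39.5% for gamma and 92.6% for alpha, names beta, and says of the hottest flask that “the catalyst dies within minutes and the product then sits racemising for the rest of the hour”. The flasks give 0% for zeta, 95.6% for beta, 39.1% for gamma and 92.5% for alpha, so beta leads, and gamma lies 2.9 percentage points below my figure.

A flask like zeta kept at 55 °C sits above gamma on the scale, with N at 2.47 against 1.44. Its selectivity factor is 31.2, and F then gives 21.4%. That flask ends at an excess of 21.2%, with right-handed product at 4.99% of the substrates charged.

The numbers of this flask are made up; the rest is arithmetic.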